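## Structural features

The target 15 is a furan-2(5H)-one, numbered here O1–C2(=O)–C3H=C4–C5(=C6H). It carries the 4-hydroxyphenyl ring B on C4 and, through the exocyclic C5=C6 double bond, the 3-bromo-4-methoxyphenyl ring A on C6. There is no sp3 stereocentre, so no stereocentres stand next to each other. The only stereochemical element is the Z geometry of C5=C6 (ring A on the side of O1), which is also the more stable one because the E isomer would press ring A against ring B. The fragile groups are the γ-ylidene enol lactone (opened by hydroxide or alkoxide, isomerized by light), the aryl C–Br bond (lost on hydrogenolysis, halogen–metal exchange or with hot zerovalent palladium), the free phenol (oxidizable, and reactive toward sulfonylating agents) and the aryl methyl ether, which rules out boron tribromide-type deprotections. The real difficulty is not the five-membered ring but placing two similar aryl units unambiguously, ring B on C4 and ring A on C6, and reaching the oxidation level of the exocyclic alkene without disturbing C–Br. A cut through C4–C5 divides the skeleton into ring B–C4–C3–C2 and ring A–C6–C5, two arylpropanoid chains if C5 is allowed one extra carboxyl carbon. C4 is then the nucleophilic benzylic carbon of one arylpyruvate, C5 the ketone carbon of the other, O1 the aldol oxygen and C2 an ester carbon. The price is an extra hydroxyl on C3 and a carboxyl on C5 in the cyclization product, to be removed by one reduction and one oxidative decarboxylation.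

## Logic of the disconnections

15 ⇒ 14. The phenolic O–H is traced back to an O–Si bond. The phenol has to be masked through Lewis acid, triflation, palladium and lead chemistry, and a silyl ether can be removed at the end by buffered fluoride, which spares the enol lactone, C–Br and the methyl ether. Nothing is gained in skeleton; the demand on the forward step is only that the medium stays close to neutral.

14 ⇒ 13. The C5=C6 π bond is undone by reattaching a carboxyl carbon to C5 and a hydrogen to C6. This turns the stereogenic alkene into a quaternary sp3 carbon of the kind an aldol addition to a ketone produces. The forward step must remove CO2 and one C6 hydrogen oxidatively; regiochemistry is not in question because C6 holds the only β-hydrogens, and the geometry is left to product stability.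

13 ⇒ 12. The carboxyl O–H goes back to an O–C(CH3)3 bond. The carboxyl needs an ester that falls to acid without touching the lactone and that is too hindered to act as an acyl donor during ring closure. The forward step demands that the aryl silyl ether survives trifluoroacetic acid.

12 ⇒ 11 ⇒ 10. The C3–H bond is traced back to a C3–O bond, first as triflate, then as enol hydroxyl. The C3 oxygen is what remains of the ketone of the nucleophilic pyruvate, so accepting it allows the aldol disconnection. The forward reduction requires zerovalent palladium to insert into the alkenyl C–OTf bond and not into the aryl C–Br bond.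

10 ⇒ 3 + 8 (through 9). The bonds O1–C2 (lactone) and C4–C5 (aldol) are cut. This is the largest simplification of the plan: ring, quaternary carbon and the full carbon skeleton fall apart into two halves of almost equal size. The forward step must make 3 the only nucleophile and 8 the only electrophile, so 8 has to enter as the ketone and not as its enol.

3 ⇒ 2 ⇒ 1. Two O–Si bonds and then the ester O–CH3 bond are cut, arriving at a commercial acid. The demand is that esterification and silylation use bases too weak or too short-lived to start self-condensation of the pyruvate.

8 ⇒ 5 + 6 (through 7), and 5 ⇒ 4. The bond between the benzylic carbon (future C6) and the ketone carbon (future C5) is cut, then the C–Cl bond. Acylating a benzylic nucleophile with an oxalate diester delivers the α-keto ester in one step with the tert-butyl ester in place and, after cold acidic quench, as the ketone tautomer. The forward step needs magnesium to insert at the benzylic chloride and not at the aryl bromide, and the addition to stop after one equivalent.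

## Other disconnections considered

Alternative 1: Ring B is dismantled. Two of its C–C bonds are cut, leaving the alkyne of (Z)-5-(3-bromo-4-methoxybenzylidene)-4-ethynylfuran-2(5H)-one A1 and the four-carbon unit of Danishefsky's diene A2.
- Forward step: a Diels–Alder addition across the ethynyl group, then loss of methanol, would aromatize the adduct to the silyl ether A3, which needs only desilylation.
- In favour: the para relationship of oxygen and butenolide follows from the polarization of both partners (nucleophilic diene terminus to the alkyne terminus), and no redox correction at C3 or C5 is needed.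
- Against: A1 already contains the heat- and light-sensitive ylidene lactone and two further dienophilic double bonds. The terminal ynenoate is prone to polymerize at cycloaddition temperatures. Making A1 takes an alkynylation of a 4-halobutenolide and a benzylidene installation, the same operations that could attach a purchased ring B directly.
- Comparison: on mechanism the pericyclic step is at least the equal of the chosen aldol, since its partners cannot exchange roles. On step economy it is probably the better plan (about five to six steps against ten). The chosen plan is stronger in that its sensitive alkene appears only in the penultimate step and that it draws both halves from cheap arylpropanoid feedstock.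

Alternative 2: The lactone carbonyl and the C5 substituent are traced back to an aromatic furan, 2-(3-bromo-4-methoxybenzyl)-3-[4-(tert-butyldimethylsilyloxy)phenyl]furan A4.
- Forward step: singlet oxygen would add across the two α-carbons, and base-induced Kornblum–DeLaMare fragmentation of the endoperoxide would give the hydroxybutenolide A5, since only one α-carbon carries a hydrogen. Dehydration of A5 would lead to 14.
- In favour: the oxidation level is right from the start, the regiochemistry is dictated by the single α C–H, and the conditions tolerate C–Br and the silyl ether. Only dehydration and desilylation follow.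
- Against: A4 needs a regiocontrolled 2,3-disubstituted furan (benzylation next to the aryl group and not at the remote α-position), organometallic steps close to an aryl bromide, and a doubly activated benzylic CH2 prone to autoxidation. A5 equilibrates with an open keto acid, which can complicate dehydration.
- Comparison: the end game is better than that of the chosen plan (shorter, no heavy-metal oxidant, no palladium near C–Br), and the overall count is likely lower. Convergence is equal. The chosen plan is stronger in that its two halves are trivial to make, so its risk is concentrated in one step and not spread over a furan synthesis.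

Alternative 3: The C4–ring B bond and O1–C2 are cut, giving the hydroxy ynoate A6 and the boronic acid A7.
- Forward step: an arylcopper from A7 would add syn across the triple bond of A6 with the aryl group on the β-carbon. The carbinol and the ester then end up cis, so lactonization to A8 should follow in the same flask.
- In favour: regio- and stereochemistry are both set by the syn carbometalation, copper leaves the aryl bromide alone, and the assembly is highly convergent.
- Against: A8 still lacks the C5=C6 double bond, so a dehydrogenation through a silyloxyfuran, halogenation and elimination must follow. A6 derives from an enolizable arylacetaldehyde. A7 can protodeboronate in alcohol.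
- Comparison: A8 has the same structure as F2, which the chosen route reaches only in a fallback after nine steps. Up to that compound the alternative is clearly the better on step economy, and its key step is mechanistically at least as reliable. The chosen plan is stronger in the finish, because its C5 carboxyl is a built-in handle that gives the alkene in one oxidative step from 13.

Key step: step 5

Remarks on the chemistry (assumptions and design choices):
- (3-Bromo-4-methoxyphenyl)methanol 4 is assumed to be purchasable; it is otherwise one borohydride reduction away from the aldehyde.
- Arylpyruvate esters are drawn as ketones. Ester 2 is expected to be largely its Z-enol, which does not matter for step 2. Ester 8 must enter step 5 as the ketone, because TiCl4 would metalate an enol and liberate HCl, which would cleave the enolsilane and scramble the roles. Step 4 is therefore designed to release 8 as the ketone.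
- Both silyl groups of the ring B unit are tert-butyldimethylsilyl, not a labile trimethylsilyl enol ether beside a different phenol ether. One operation installs both, the enolsilane can be purified, and silyl transfer between the partners is slowed.
- The connectivity, locants and Z descriptor of the key-step partners and of the 3-hydroxybutenolide product were checked against each other and are consistent; no correction was needed.

## Steps

Step 1
Reactants: 1 4-hydroxyphenylpyruvic acid
Product: 2 methyl 3-(4-hydroxyphenyl)-2-oxopropanoate
Conditions: MeI, KHCO3, DMF, rt
Reagents that add atoms: iodomethane, CI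
Why: Carboxylate O-alkylation (SN2): bicarbonate deprotonates only the α-keto acid, so iodomethane esterifies it while phenol and enol stay free; the weak base should keep self-aldol dimerization of the pyruvate low.

Step 2
Reactants: 2 methyl 3-(4-hydroxyphenyl)-2-oxopropanoate
Product: 3 methyl (Z)-2-(tert-butyldimethylsilyloxy)-3-[4-(tert-butyldimethylsilyloxy)phenyl]acrylate
Conditions: TBSOTf, Et3N, CH2Cl2, −78 to 0 °C
Reagents that add atoms: tert-butyldimethylsilyl trifluoromethanesulfonate, CC(C)(C)[Si](C)(C)OS(=O)(=O)C(F)(F)F
Why: Silyl triflate with an amine base silylates the phenol and traps the pyruvate as its enol ether in one operation (standard enolsilane formation). The Z isomer, aryl trans to the ester, should predominate, and either geometry would serve because C4 becomes sp2 in step 5.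

Step 3
Reactants: 4 (3-bromo-4-methoxyphenyl)methanol
Product: 5 2-bromo-4-(chloromethyl)-1-methoxybenzene
Conditions: SOCl2, DMF (cat.), CH2Cl2, 0 °C to rt
Reagents that add atoms: thionyl chloride, O=S(Cl)Cl
Why: Standard conversion of a benzylic alcohol into the chloride through its chlorosulfite; the chloride is preferred to the bromide because it gives less Wurtz coupling in step 4.

Step 4
Reactants: 5 2-bromo-4-(chloromethyl)-1-methoxybenzene; 6 di-tert-butyl oxalate
Product: 8 tert-butyl 3-(3-bromo-4-methoxyphenyl)-2-oxopropanoate (keto tautomer), via benzylic Grignard reagent 7 (not isolated)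
Conditions: Mg, 2-MeTHF, 0 °C; then 6 (excess), THF, −78 °C; 1 M HCl, −78 to 0 °C
Reagents that add atoms: none
Why: Magnesium inserts into the benzylic C–Cl bond faster than into the aryl C–Br bond at 0 °C (Grignard formation), and addition to an excess of the hindered oxalate diester at −78 °C stops at the tetrahedral magnesium hemiketal (classic α-keto ester synthesis). The ketone is set free only by the cold acidic quench, so 8 should be obtained as the keto tautomer and is used promptly.

Step 5
Reactants: 3 methyl (Z)-2-(tert-butyldimethylsilyloxy)-3-[4-(tert-butyldimethylsilyloxy)phenyl]acrylate; 8 tert-butyl 3-(3-bromo-4-methoxyphenyl)-2-oxopropanoate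
Product: 10 tert-butyl 2-(3-bromo-4-methoxybenzyl)-3-[4-(tert-butyldimethylsilyloxy)phenyl]-4-hydroxy-5-oxo-2,5-dihydrofuran-2-carboxylate (racemic), via open-chain aldol adduct 9 (not isolated)
Conditions: 8, TiCl4, CH2Cl2, −78 °C; then 3, −78 to −40 °C; aq. NaHCO3; PPTS (cat.), CH2Cl2, rt
Reagents that add atoms: none
Why: TiCl4 binds the ketone and ester oxygens of 8 in a five-membered chelate, which makes the ketone carbon (future C5) strongly electrophilic; enolsilane 3 attacks through its benzylic carbon (future C4) in a Mukaiyama aldol addition, and loss of the silyl group leaves the titanium alkoxide of 9. The closest known reaction types are the chelation-controlled Mukaiyama addition of enolsilanes to pyruvate esters and the aldol–lactonization of pyruvates to isotetronic acids (3-hydroxybutenolides). The C5 alkoxide then attacks the methyl ester carbonyl (future C2) of the ring B unit in a 5-exo-trig closure that expels methanol, and the α-keto lactone enolizes toward C4 to the conjugated 3-hydroxybutenolide, which erases the C4 stereocentre of 9. C5 is the one new stereocentre that persists; nothing controls it and nothing needs to, because 10 is racemic and C5 becomes sp2 in step 9, so neither enolsilane geometry nor facial selectivity matters. The selectivity the step needs is cross- against homo-coupling and the right direction of cross-coupling: only the ring B unit is present as an enolsilane, 8 enters as the non-enolized ketone and is the only 1,2-dicarbonyl that TiCl4 can chelate, and no base is present to move protons between the partners. The esters add a second safeguard: ring closure uses the ester of the nucleophilic unit, so only adducts in which the methyl ester unit of ring B was the nucleophile can lactonize readily, whereas adducts with the hindered tert-butyl ester in that role stay open. The low temperature should keep the tert-butyl ester and the aryl silyl ether intact toward TiCl4, and catalytic PPTS after work-up completes the closure of any 9 that survives.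

Step 6
Reactants: 10 tert-butyl 2-(3-bromo-4-methoxybenzyl)-3-[4-(tert-butyldimethylsilyloxy)phenyl]-4-hydroxy-5-oxo-2,5-dihydrofuran-2-carboxylate
Product: 11 tert-butyl 2-(3-bromo-4-methoxybenzyl)-3-[4-(tert-butyldimethylsilyloxy)phenyl]-5-oxo-4-{[(trifluoromethyl)sulfonyl]oxy}-2,5-dihydrofuran-2-carboxylate (racemic)
Conditions: Tf2O, pyridine, CH2Cl2, −78 to 0 °C
Reagents that add atoms: trifluoromethanesulfonic anhydride, O=S(=O)(OS(=O)(=O)C(F)(F)F)C(F)(F)F
Why: O-Sulfonylation of the acidic enol of the α-keto lactone gives a stable alkenyl triflate; the phenol is masked, so C3–OH is the only hydroxyl, and no stereocentre is touched.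

Step 7
Reactants: 11 tert-butyl 2-(3-bromo-4-methoxybenzyl)-3-[4-(tert-butyldimethylsilyloxy)phenyl]-5-oxo-4-{[(trifluoromethyl)sulfonyl]oxy}-2,5-dihydrofuran-2-carboxylate
Product: 12 tert-butyl 2-(3-bromo-4-methoxybenzyl)-3-[4-(tert-butyldimethylsilyloxy)phenyl]-5-oxo-2,5-dihydrofuran-2-carboxylate (racemic)
Conditions: Pd(OAc)2 (cat.), PPh3, HCO2H, Bu3N, DMF, 40 °C
Reagents that add atoms: none
Why: Palladium-catalysed formate reduction of an alkenyl triflate: zerovalent palladium inserts into the electron-poor C3–OTf bond, formate exchanges for triflate, CO2 is lost and C–H reductive elimination follows. With PPh3 at 40 °C the electron-rich, ortho-alkoxy aryl bromide should undergo oxidative addition much more slowly and survive.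

Step 8
Reactants: 12 tert-butyl 2-(3-bromo-4-methoxybenzyl)-3-[4-(tert-butyldimethylsilyloxy)phenyl]-5-oxo-2,5-dihydrofuran-2-carboxylate
Product: 13 2-(3-bromo-4-methoxybenzyl)-3-[4-(tert-butyldimethylsilyloxy)phenyl]-5-oxo-2,5-dihydrofuran-2-carboxylic acid (racemic)
Conditions: TFA, CH2Cl2, 0 °C to rt
Reagents that add atoms: none
Why: Acidolysis of the tert-butyl ester through the tert-butyl cation (E1, isobutene) leaves the lactone, the aryl bromide and the aryl silyl ether, whose oxygen is made less basic by the para acceptor; the acid is kept protonated and used at once to avoid premature loss of CO2.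

Step 9
Reactants: 13 2-(3-bromo-4-methoxybenzyl)-3-[4-(tert-butyldimethylsilyloxy)phenyl]-5-oxo-2,5-dihydrofuran-2-carboxylic acid
Product: 14 (Z)-5-(3-bromo-4-methoxybenzylidene)-4-[4-(tert-butyldimethylsilyloxy)phenyl]furan-2(5H)-one
Conditions: Pb(OAc)4, Cu(OAc)2 (cat.), pyridine, PhCl, 80 °C, dark
Reagents that add atoms: none
Why: Kochi-type oxidative decarboxylation: the lead carboxylate of 13 fragments to CO2 and a C5 radical that is tertiary, oxygen-substituted and allylic; Cu(OAc)2 oxidizes it, and the only β-hydrogens, those on C6, are lost to give the conjugated enol lactone. The Z geometry is set by product stability, since the E isomer would force ring A against ring B on C4.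

Step 10
Reactants: 14 (Z)-5-(3-bromo-4-methoxybenzylidene)-4-[4-(tert-butyldimethylsilyloxy)phenyl]furan-2(5H)-one
Product: 15 (Z)-5-(3-bromo-4-methoxybenzylidene)-4-(4-hydroxyphenyl)furan-2(5H)-one
Conditions: TBAF, AcOH, THF, 0 °C, dark
Reagents that add atoms: none
Why: Fluoride cleaves the aryl O–Si bond; buffering with acetic acid keeps the medium close to neutral so that the enol lactone is not opened and the Z alkene is not disturbed.

## Compound list

1 | 4-hydroxyphenylpyruvic acid, 3-(4-hydroxyphenyl)-2-oxopropanoic acid | OC(=O)C(=O)Cc1ccc(O)cc1 | starting material
2 | methyl 3-(4-hydroxyphenyl)-2-oxopropanoate (largely present as its Z-enol) | COC(=O)C(=O)Cc1ccc(O)cc1 | intermediate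
3 | methyl (Z)-2-(tert-butyldimethylsilyloxy)-3-[4-(tert-butyldimethylsilyloxy)phenyl]acrylate | COC(=O)/C(O[Si](C)(C)C(C)(C)C)=C/c1ccc(O[Si](C)(C)C(C)(C)C)cc1 | intermediate
4 | (3-bromo-4-methoxyphenyl)methanol | COc1ccc(CO)cc1Br | starting material
5 | 2-bromo-4-(chloromethyl)-1-methoxybenzene (3-bromo-4-methoxybenzyl chloride) | COc1ccc(CCl)cc1Br | intermediate
6 | di-tert-butyl oxalate | CC(C)(C)OC(=O)C(=O)OC(C)(C)C | starting material
7 | (3-bromo-4-methoxybenzyl)magnesium chloride | COc1ccc(C[Mg]Cl)cc1Br | intermediate (not isolated)
8 | tert-butyl 3-(3-bromo-4-methoxyphenyl)-2-oxopropanoate (keto tautomer) | CC(C)(C)OC(=O)C(=O)Cc1ccc(OC)c(Br)c1 | intermediate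
9 | 1-tert-butyl 5-methyl 2-(3-bromo-4-methoxybenzyl)-3-[4-(tert-butyldimethylsilyloxy)phenyl]-2-hydroxy-4-oxopentanedioate (diastereomer mixture, racemic; titanium alkoxide in the flask) | COC(=O)C(=O)C(c1ccc(O[Si](C)(C)C(C)(C)C)cc1)C(O)(Cc1ccc(OC)c(Br)c1)C(=O)OC(C)(C)C | intermediate (not isolated)
10 | tert-butyl 2-(3-bromo-4-methoxybenzyl)-3-[4-(tert-butyldimethylsilyloxy)phenyl]-4-hydroxy-5-oxo-2,5-dihydrofuran-2-carboxylate (racemic) | CC(C)(C)OC(=O)C1(Cc2ccc(OC)c(Br)c2)OC(=O)C(O)=C1c1ccc(O[Si](C)(C)C(C)(C)C)cc1 | intermediate
11 | tert-butyl 2-(3-bromo-4-methoxybenzyl)-3-[4-(tert-butyldimethylsilyloxy)phenyl]-5-oxo-4-{[(trifluoromethyl)sulfonyl]oxy}-2,5-dihydrofuran-2-carboxylate (racemic) | CC(C)(C)OC(=O)C1(Cc2ccc(OC)c(Br)c2)OC(=O)C(OS(=O)(=O)C(F)(F)F)=C1c1ccc(O[Si](C)(C)C(C)(C)C)cc1 | intermediate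
12 | tert-butyl 2-(3-bromo-4-methoxybenzyl)-3-[4-(tert-butyldimethylsilyloxy)phenyl]-5-oxo-2,5-dihydrofuran-2-carboxylate (racemic) | CC(C)(C)OC(=O)C1(Cc2ccc(OC)c(Br)c2)OC(=O)C=C1c1ccc(O[Si](C)(C)C(C)(C)C)cc1 | intermediate
13 | 2-(3-bromo-4-methoxybenzyl)-3-[4-(tert-butyldimethylsilyloxy)phenyl]-5-oxo-2,5-dihydrofuran-2-carboxylic acid (racemic) | OC(=O)C1(Cc2ccc(OC)c(Br)c2)OC(=O)C=C1c1ccc(O[Si](C)(C)C(C)(C)C)cc1 | intermediate
14 | (Z)-5-(3-bromo-4-methoxybenzylidene)-4-[4-(tert-butyldimethylsilyloxy)phenyl]furan-2(5H)-one | COc1ccc(/C=C2\OC(=O)C=C2c2ccc(O[Si](C)(C)C(C)(C)C)cc2)cc1Br | intermediate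
15 | (Z)-5-(3-bromo-4-methoxybenzylidene)-4-(4-hydroxyphenyl)furan-2(5H)-one | COc1ccc(/C=C2\OC(=O)C=C2c2ccc(O)cc2)cc1Br | target

## Step count and least certain steps

Total step count: 10. Longest linear sequence: 8 steps (steps 3, 4 and 5 to 10 from 4; equally steps 1, 2 and 5 to 10 from 1).

Step 5 (key step). The most likely failure is exchange of roles between the partners. If 8 has tautomerized to its enol before use, TiCl4 metalates it and releases HCl, the acid cleaves the enolsilane, and homo-coupling of the ring B unit or addition in the inverted sense then competes. Slow addition to the hindered ketone and loss of the tert-butyl ester on warming are the secondary risks. The fallback gives up the directed Lewis acid addition for an equilibrating, base-promoted aldol–lactonization, a known reaction of arylpyruvate esters. It sets out from 3 and returns at 10.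
- Brief treatment of 3 with dilute HCl in THF at 0 °C should remove only the enol silyl group by C-protonation and give methyl 3-[4-(tert-butyldimethylsilyloxy)phenyl]-2-oxopropanoate F1.
- F1 is added slowly to about two equivalents of 8 and DBU in MeCN at 0 °C, and acidification should give 10.
- The tautomeric state of 8 no longer matters under these conditions.
- The cross product forms at a rate first order in F1 and the ring B homodimer second order, so slow addition favours the cross product.
- Adducts in which 8 was the nucleophile cannot close onto a tert-butyl ester and revert by retro-aldol.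

Step 9. The most likely failure is non-oxidative loss of CO2 through the stabilized furanolate before the lead carboxylate is oxidized, or capture of the C5 cation by acetate without elimination. The fallback separates decarboxylation from oxidation. It sets out from 13 and returns at 14.
- Warming 13 with catalytic Et3N in DMF should expel CO2 and give 5-(3-bromo-4-methoxybenzyl)-4-[4-(tert-butyldimethylsilyloxy)phenyl]furan-2(5H)-one F2.
- TBSOTf and Et3N convert F2 into the 2-silyloxyfuran tert-butyl{[5-(3-bromo-4-methoxybenzyl)-4-(4-(tert-butyldimethylsilyloxy)phenyl)furan-2-yl]oxy}dimethylsilane F3.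
- NBS in THF at −78 °C brominates C5 to give 5-bromo-5-(3-bromo-4-methoxybenzyl)-4-[4-(tert-butyldimethylsilyloxy)phenyl]furan-2(5H)-one F4.
- Addition of Et3N and warming remove HBr across C5–C6 to give 14.

Step 7. The most likely failure is competing oxidative addition of zerovalent palladium into the aryl C–Br bond, followed by hydrodebromination of ring A. The fallback accepts that loss and reinstalls the bromine by electrophilic substitution. It sets out from 11 and returns at 12.
- The reduction is driven to completion with excess HCO2H and Bu3N at 80 °C, so that both C–OTf and C–Br are reduced, giving tert-butyl 2-(4-methoxybenzyl)-3-[4-(tert-butyldimethylsilyloxy)phenyl]-5-oxo-2,5-dihydrofuran-2-carboxylate F5.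
- NBS in MeCN at rt should then brominate ring A ortho to the methoxy group and return 12.
- The para position of ring A is blocked, ring B is deactivated by conjugation with the lactone, and its ortho positions are screened by the silyl group.

Step 4. The most likely failures are Wurtz homocoupling of the electron-rich benzylic Grignard reagent, some magnesium insertion at the aryl bromide, and enolization of 8 during isolation. The fallback reverses the polarity of the benzylic carbon and avoids magnesium. It sets out from 5 and returns at 8.
- tert-Butyl 1,3-dithiane-2-carboxylate F6 is prepared from 2-lithio-1,3-dithiane and Boc2O.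
- Its sodium salt (NaH, DMF, 0 °C) is alkylated by 5 to give tert-butyl 2-(3-bromo-4-methoxybenzyl)-1,3-dithiane-2-carboxylate F7.
- Hydrolysis of the dithioketal with MeI and CaCO3 in aqueous MeCN releases 8, again as the ketone.

## Further compounds

F1 | step 5 | methyl 3-[4-(tert-butyldimethylsilyloxy)phenyl]-2-oxopropanoate | COC(=O)C(=O)Cc1ccc(O[Si](C)(C)C(C)(C)C)cc1
F2 | step 9 | 5-(3-bromo-4-methoxybenzyl)-4-[4-(tert-butyldimethylsilyloxy)phenyl]furan-2(5H)-one (racemic) | COc1ccc(CC2OC(=O)C=C2c2ccc(O[Si](C)(C)C(C)(C)C)cc2)cc1Br
F3 | step 9 | tert-butyl{[5-(3-bromo-4-methoxybenzyl)-4-(4-(tert-butyldimethylsilyloxy)phenyl)furan-2-yl]oxy}dimethylsilane | COc1ccc(Cc2oc(O[Si](C)(C)C(C)(C)C)cc2-c2ccc(O[Si](C)(C)C(C)(C)C)cc2)cc1Br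
F4 | step 9 | 5-bromo-5-(3-bromo-4-methoxybenzyl)-4-[4-(tert-butyldimethylsilyloxy)phenyl]furan-2(5H)-one (racemic) | COc1ccc(CC2(Br)OC(=O)C=C2c2ccc(O[Si](C)(C)C(C)(C)C)cc2)cc1Br
F5 | step 7 | tert-butyl 2-(4-methoxybenzyl)-3-[4-(tert-butyldimethylsilyloxy)phenyl]-5-oxo-2,5-dihydrofuran-2-carboxylate (racemic) | CC(C)(C)OC(=O)C1(Cc2ccc(OC)cc2)OC(=O)C=C1c1ccc(O[Si](C)(C)C(C)(C)C)cc1
F6 | step 4 | tert-butyl 1,3-dithiane-2-carboxylate | CC(C)(C)OC(=O)C1SCCCS1
F7 | step 4 | tert-butyl 2-(3-bromo-4-methoxybenzyl)-1,3-dithiane-2-carboxylate | CC(C)(C)OC(=O)C1(Cc2ccc(OC)c(Br)c2)SCCCS1
A1 | alternative 1 | (Z)-5-(3-bromo-4-methoxybenzylidene)-4-ethynylfuran-2(5H)-one | COc1ccc(/C=C2\OC(=O)C=C2C#C)cc1Br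
A2 | alternative 1 | Danishefsky's diene, (E)-1-methoxy-3-(trimethylsilyloxy)buta-1,3-diene | CO/C=C/C(=C)O[Si](C)(C)C
A3 | alternative 1 | O-trimethylsilyl ether of the target | COc1ccc(/C=C2\OC(=O)C=C2c2ccc(O[Si](C)(C)C)cc2)cc1Br
A4 | alternative 2 | 2-(3-bromo-4-methoxybenzyl)-3-[4-(tert-butyldimethylsilyloxy)phenyl]furan | COc1ccc(Cc2occc2-c2ccc(O[Si](C)(C)C(C)(C)C)cc2)cc1Br
A5 | alternative 2 | 5-(3-bromo-4-methoxybenzyl)-5-hydroxy-4-[4-(tert-butyldimethylsilyloxy)phenyl]furan-2(5H)-one (racemic) | COc1ccc(CC2(O)OC(=O)C=C2c2ccc(O[Si](C)(C)C(C)(C)C)cc2)cc1Br
A6 | alternative 3 | methyl 5-(3-bromo-4-methoxyphenyl)-4-hydroxypent-2-ynoate (racemic) | COC(=O)C#CC(O)Cc1ccc(OC)c(Br)c1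
A7 | alternative 3 | [4-(tert-butyldimethylsilyloxy)phenyl]boronic acid | CC(C)(C)[Si](C)(C)Oc1ccc(B(O)O)cc1
A8 | alternative 3 | 5-(3-bromo-4-methoxybenzyl)-4-[4-(tert-butyldimethylsilyloxy)phenyl]furan-2(5H)-one (racemic) | COc1ccc(CC2OC(=O)C=C2c2ccc(O[Si](C)(C)C(C)(C)C)cc2)cc1Br
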